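The plan cuts ring E twice, between C3' and C4' and between O1' and C2'. It exploits that ring F carries O1' next to a bare benzylic CH2 (C4'), so that ring F can be unmasked as the parent o-quinone methide, and that C2'–C3' can be read as the carboxyl and α-carbons of an acetic acid arm on D6. One carbene-catalysed annulation then forges both bonds, closes ring E as a dihydrocoumarin and fixes C3' from the catalyst. Its precursor is the complete (3R,4S) upper chroman (rings A to D, phenols benzylated) bearing a D6 acetyl imidazole, built by an Evans aldol and a Friedel–Crafts closure of ring C, together with a silylated ring F bromomethylphenol.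

Key step: step 18

Labels: ring A (benzo) and ring C (pyran: O1, C2, C3, C4, C4a, C8a) make up the upper chroman; ring B is the aryl group on C3; ring D is the central arene (D1 bonded to C4, D2 methoxy, D4 oxygen, D6 bonded to C3'); ring E (pyran: O1', C2', C3', C4', C4a', C8a') and ring F (benzo) make up the lower chroman.

Remark on the chemistry: which enantiomer of the aminoindanol triazolium salt delivers 3'R cannot be read off with certainty for an α-aryl enolate of this size. The (5aR,10bS) salt is written; its sense is to be checked on phenylacetyl imidazole before use, and the (5aS,10bR) salt is taken if the check points the other way.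

Remark on the chemistry: 3-(benzyloxy)phenol and (S)-4-benzyl-1,3-oxazolidin-2-one are bought. The two partners of step 18 keep the protecting groups shown (four benzyl ethers, one silyl group); the labile bromide is made last and added slowly.

Step 1
Reactants: 1 methyl 2-(3,5-dihydroxyphenyl)acetate
Product: 3 methyl 2-(2-formyl-3,5-dihydroxyphenyl)acetate, via aryl iminium chloride 2 (not isolated)
Conditions: POCl3, DMF, MeCN, 0 °C to rt; then H2O, 50 °C
Reagents that add atoms: N,N-dimethylformamide, CN(C)C=O; water, O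
Why: Vilsmeier–Haack formylation of the resorcinol should take place next to the acetate arm (para to one hydroxyl, ortho to the other; the two such carbons are equivalent), as in the formylation of orcinol, which puts the future C4 carbon on D1.

Step 2
Reactants: 3 methyl 2-(2-formyl-3,5-dihydroxyphenyl)acetate
Product: 4 methyl 2-[5-(benzyloxy)-2-formyl-3-hydroxyphenyl]acetate
Conditions: BnBr (1.05 equiv), NaHCO3, KI (cat.), MeCN, 70 °C
Reagents that add atoms: benzyl bromide, BrCc1ccccc1
Why: In this Williamson etherification the hydroxyl para to the formyl group is the more acidic and is not held in the hydrogen bond to the carbonyl, so a weak base should benzylate it alone (D4), as known for 2,4-dihydroxybenzaldehyde.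

Step 3
Reactants: 4 methyl 2-[5-(benzyloxy)-2-formyl-3-hydroxyphenyl]acetate
Product: 5 methyl 2-[5-(benzyloxy)-2-formyl-3-methoxyphenyl]acetate
Conditions: MeI, K2CO3, acetone, 50 °C
Reagents that add atoms: iodomethane, CI
Why: Williamson methylation of the remaining chelated hydroxyl gives the D2 methyl ether, and carbonate is too weak to deprotonate the arylacetate methylene.

Step 4
Reactants: 6 2,6-dimethoxyphenol
Product: 7 2-(benzyloxy)-1,3-dimethoxybenzene
Conditions: BnBr, K2CO3, DMF, 60 °C
Reagents that add atoms: benzyl bromide, BrCc1ccccc1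
Why: Williamson benzylation of the flanked phenol protects the ring B hydroxyl in the form in which it is carried to the last step.

Step 5
Reactants: 7 2-(benzyloxy)-1,3-dimethoxybenzene
Product: 8 3-(benzyloxy)-1-bromo-2,4-dimethoxybenzene
Conditions: NBS, MeCN, 0 °C to rt
Reagents that add atoms: N-bromosuccinimide, O=C1CCC(=O)N1Br
Why: Electrophilic bromination of the 1,2,3-trioxygenated ring should go para to a methoxy group, as for 1,2,3-trimethoxybenzene, because the flanked central ether is twisted out of conjugation.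

Step 6
Reactants: 8 3-(benzyloxy)-1-bromo-2,4-dimethoxybenzene
Product: 9 tert-butyl 2-[3-(benzyloxy)-2,4-dimethoxyphenyl]acetate
Conditions: BrZnCH2CO2t-Bu (1.3 equiv), Pd(dba)2 (2 mol%), P(t-Bu)3 (2 mol%), THF, rt to 50 °C
Reagents that add atoms: (2-tert-butoxy-2-oxoethyl)zinc bromide, CC(C)(C)OC(=O)C[Zn]Br
Why: Palladium-catalysed α-arylation with a Reformatsky reagent couples the aryl bromide under neutral conditions, tolerates the ortho-methoxy group and stops at monoarylation.

Step 7
Reactants: 9 tert-butyl 2-[3-(benzyloxy)-2,4-dimethoxyphenyl]acetate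
Product: 10 2-[3-(benzyloxy)-2,4-dimethoxyphenyl]acetic acid
Conditions: TFA/CH2Cl2 (1:3), 0 °C to rt
Reagents that add atoms: none
Why: Acidolysis of the tert-butyl ester with loss of 2-methylpropene frees the acid, and aryl benzyl and methyl ethers withstand brief TFA at room temperature.

Step 8
Reactants: 10 2-[3-(benzyloxy)-2,4-dimethoxyphenyl]acetic acid; 11 (S)-4-benzyl-1,3-oxazolidin-2-one
Product: 13 (S)-4-benzyl-3-{2-[3-(benzyloxy)-2,4-dimethoxyphenyl]acetyl}-1,3-oxazolidin-2-one, via mixed pivalic anhydride 12 (not isolated)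
Conditions: PivCl, Et3N, THF, −20 °C; then 11, LiCl, rt
Reagents that add atoms: none
Why: N-acylation of the oxazolidinone through the mixed anhydride is a standard one-pot procedure, and the hindered pivaloyl carbonyl does not compete.

Step 9
Reactants: 13 ring B arylacetyl oxazolidinone; 5 ring D aldehyde
Product: 16 (S)-4-benzyl-3-[(2S,3S)-2-[3-(benzyloxy)-2,4-dimethoxyphenyl]-3-hydroxy-3-{4-(benzyloxy)-2-methoxy-6-(2-methoxy-2-oxoethyl)phenyl}propanoyl]-1,3-oxazolidin-2-one, via Z-boron enolate 14 (not isolated), via boron aldolate 15 (not isolated)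
Conditions: Bu2BOTf, i-Pr2NEt, CH2Cl2, 0 °C; 5, −78 to 0 °C; pH 7 buffer, MeOH, H2O2, 0 °C
Reagents that add atoms: none
Why: In this Evans syn-aldol reaction the Z-boron enolate reacts through a Zimmerman–Traxler chair with the auxiliary carbonyl turned away, so the benzyl group of the (S)-oxazolidinone should fix the α-carbon as S (it becomes C3 with R configuration), while the syn carbinol centre is erased in step 12.

Step 10
Reactants: 16 aldol adduct
Product: 18 (S)-6-(benzyloxy)-1-{(R)-1-[3-(benzyloxy)-2,4-dimethoxyphenyl]-2-hydroxyethyl}-8-methoxyisochroman-3-one, via diol ester 17 (not isolated)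
Conditions: NaBH4, THF/H2O (4:1), 0 °C to rt; extractive work-up; then DBU (0.3 equiv), toluene, 50 °C
Reagents that add atoms: none
Why: Borohydride in wet THF reduces the activated exocyclic imide carbonyl (reductive removal of the auxiliary) and spares the methyl arylacetate, and base-catalysed lactonisation of the benzylic hydroxyl onto that ester then gives the six-membered 3-isochromanone, which masks the carbinol and the acid in one ring without touching C3.

Step 11
Reactants: 18 lactone alcohol; 19 3-(benzyloxy)phenol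
Product: 20 (S)-6-(benzyloxy)-1-{(R)-1-[3-(benzyloxy)-2,4-dimethoxyphenyl]-2-[3-(benzyloxy)phenoxy]ethyl}-8-methoxyisochroman-3-one
Conditions: PPh3, DIAD, THF, 0 °C to rt
Reagents that add atoms: none
Why: Mitsunobu etherification of the only free (primary) hydroxyl with the phenol forms the O1–C2 bond by SN2 displacement at C2 and so attaches ring A.

Step 12
Reactants: 20 aryl ether lactone
Product: 21 2-{5-(benzyloxy)-2-[(3R,4S)-7-(benzyloxy)-3-[3-(benzyloxy)-2,4-dimethoxyphenyl]chroman-4-yl]-3-methoxyphenyl}acetic acid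
Conditions: TFA/CH2Cl2 (1:9), 0 °C
Reagents that add atoms: none
Why: In this intramolecular Friedel–Crafts alkylation with a benzylic lactone as leaving group, acid ionises the C–O bond to a cation stabilised by the ortho-methoxy and para-benzyloxy groups of ring D, and ring A should attack through the carbon para to its benzyloxy group faster than H3 is lost, closing ring C with the C4 aryl trans to the C3 aryl (both pseudo-equatorial) and releasing the acetic acid arm directly.

Step 13
Reactants: 21 upper-unit arylacetic acid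
Product: 22 2-{5-(benzyloxy)-2-[(3R,4S)-7-(benzyloxy)-3-[3-(benzyloxy)-2,4-dimethoxyphenyl]chroman-4-yl]-3-methoxyphenyl}-1-(1H-imidazol-1-yl)ethan-1-one
Conditions: CDI (1.2 equiv), CH2Cl2, rt
Reagents that add atoms: 1,1'-carbonyldiimidazole, O=C(n1ccnc1)n1ccnc1
Why: Acyl transfer from carbonyldiimidazole converts the acid into the acyl imidazole with loss of CO2 and imidazole, without added base and without risk to the benzylic stereocentres.

Step 14
Reactants: 23 2,4-dihydroxybenzaldehyde
Product: 24 4-(benzyloxy)-2-hydroxybenzaldehyde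
Conditions: BnBr (1.05 equiv), NaHCO3, KI (cat.), MeCN, 70 °C
Reagents that add atoms: benzyl bromide, BrCc1ccccc1
Why: Williamson etherification with a weak base should benzylate only the 4-hydroxyl, since the 2-hydroxyl is held in the hydrogen bond to the formyl group.

Step 15
Reactants: 24 4-(benzyloxy)-2-hydroxybenzaldehyde
Product: 25 4-(benzyloxy)-2-[(tert-butyldimethylsilyl)oxy]benzaldehyde
Conditions: TBSCl, imidazole, DMF, rt
Reagents that add atoms: tert-butyldimethylsilyl chloride, CC(C)(C)[Si](C)(C)Cl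
Why: Silylation of the phenol under imidazole catalysis installs the fluoride-labile trigger that later releases the ring F phenoxide.

Step 16
Reactants: 25 4-(benzyloxy)-2-[(tert-butyldimethylsilyl)oxy]benzaldehyde
Product: 26 {4-(benzyloxy)-2-[(tert-butyldimethylsilyl)oxy]phenyl}methanol
Conditions: NaBH4, MeOH/THF, 0 °C, short reaction time
Reagents that add atoms: none
Why: Borohydride reduction of the aldehyde at 0 °C is fast enough that the silyl group should stay on the phenol oxygen.

Step 17
Reactants: 26 {4-(benzyloxy)-2-[(tert-butyldimethylsilyl)oxy]phenyl}methanol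
Product: 27 [5-(benzyloxy)-2-(bromomethyl)phenoxy](tert-butyl)dimethylsilane
Conditions: CBr4, PPh3, CH2Cl2, 0 °C; quick filtration through silica; used at once
Reagents that add atoms: tetrabromomethane, BrC(Br)(Br)Br
Why: The Appel bromination works under neutral conditions, so the aryl silyl ether survives, and the easily ionised para-alkoxybenzyl bromide is not stored.

Step 18
Reactants: 22 upper-unit acyl imidazole; 27 silylated ring F bromomethylphenol
Product: 29 (R)-7-(benzyloxy)-3-{5-(benzyloxy)-2-[(3R,4S)-7-(benzyloxy)-3-[3-(benzyloxy)-2,4-dimethoxyphenyl]chroman-4-yl]-3-methoxyphenyl}chroman-2-one, via ring F o-quinone methide 28 (not isolated)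
Conditions: (5aR,10bS)-2-mesityl-5a,10b-dihydro-4H,6H-indeno[2,1-b][1,2,4]triazolo[4,3-d][1,4]oxazin-2-ium tetrafluoroborate (20 mol%), CsF (3 equiv), 18-crown-6 (3 equiv), THF, −20 °C, 27 (2 equiv) added over 2 h
Reagents that add atoms: none
Why: Fluoride cleaves the aryl silyl ether of 27 and the phenoxide ejects bromide to give the o-quinone methide 28, while the free carbene displaces imidazole from 22 and the acyl azolium is deprotonated to its enolate; the enolate carbon C3' adds to the exocyclic methylene C4' with rearomatisation of ring F, and the phenoxide so formed is acylated by the acyl azolium, which forms O1'–C2' and returns the carbene. The closest known reaction is the carbene-catalysed formal [4+2] annulation of acyl imidazoles with fluoride-generated o-quinone methides to 3-substituted dihydrocoumarins. Ring E closes by 6-exo-trig attack of the phenoxide oxygen on the acyl azolium carbonyl. The only new stereocentre, C3', should be set by the enolate face that the aminoindanol framework of the catalyst leaves open and not by the distant C3 and C4 centres, so a mismatched pairing can be answered with the enantiomeric salt. The step needs this facial selectivity and clean C-alkylation at a single carbon; the substrates secure the latter because C4' is the only electrophilic terminus and is unsubstituted, every other phenol is a benzyl ether, 27 holds the only silyl group and the acyl imidazole is the only activated enolisable carbonyl. Slow addition of 27 keeps the methide scarce against the hindered enolate, and the base-labile α-aryl lactone is reduced without storage.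

Step 19
Reactants: 29 dihydrocoumarin
Product: 30 5-(benzyloxy)-2-[(R)-2-{5-(benzyloxy)-2-[(3R,4S)-7-(benzyloxy)-3-[3-(benzyloxy)-2,4-dimethoxyphenyl]chroman-4-yl]-3-methoxyphenyl}-3-hydroxypropyl]phenol
Conditions: LiAlH4, THF, −10 to 0 °C
Reagents that add atoms: none
Why: Hydride reduction of the aryl lactone to the primary alcohol and the ring F phenol should outrun any base-induced epimerisation, and afterwards C3' is no longer α to a carbonyl.

Step 20
Reactants: 30 phenol alcohol
Product: 31 (3R,4S)-7-(benzyloxy)-4-{4-(benzyloxy)-2-[(R)-7-(benzyloxy)chroman-3-yl]-6-methoxyphenyl}-3-[3-(benzyloxy)-2,4-dimethoxyphenyl]chroman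
Conditions: PPh3, DIAD, THF, 0 °C to rt
Reagents that add atoms: none
Why: Intramolecular Mitsunobu etherification lets the phenol displace the activated primary hydroxyl at C2' (6-exo-tet), the standard isoflavan ring closure, and C3' takes no part.

Step 21
Reactants: 31 tetrabenzyl ether
Product: 32 (3R,4S)-4-{4-hydroxy-2-[(R)-7-hydroxychroman-3-yl]-6-methoxyphenyl}-3-(3-hydroxy-2,4-dimethoxyphenyl)chroman-7-ol
Conditions: H2 (1 atm), Pd/C (10% palladium on carbon), THF/MeOH, rt
Reagents that add atoms: none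
Why: Hydrogenolysis cleaves the four aryl benzyl ethers, while the chroman O–CH2 bonds (not benzylic) and the diarylmethine C4 should be inert under these conditions.

Compound list
1 | methyl 2-(3,5-dihydroxyphenyl)acetate | COC(=O)Cc1cc(O)cc(O)c1 | starting material
2 | N-[2,4-dihydroxy-6-(2-methoxy-2-oxoethyl)benzylidene]-N-methylmethanaminium chloride | COC(=O)Cc1cc(O)cc(O)c1C=[N+](C)C.[Cl-] | intermediate (not isolated)
3 | methyl 2-(2-formyl-3,5-dihydroxyphenyl)acetate | COC(=O)Cc1cc(O)cc(O)c1C=O | intermediate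
4 | methyl 2-[5-(benzyloxy)-2-formyl-3-hydroxyphenyl]acetate | COC(=O)Cc1cc(OCc2ccccc2)cc(O)c1C=O | intermediate
5 | methyl 2-[5-(benzyloxy)-2-formyl-3-methoxyphenyl]acetate | COC(=O)Cc1cc(OCc2ccccc2)cc(OC)c1C=O | intermediate
6 | 2,6-dimethoxyphenol | COc1cccc(OC)c1O | starting material
7 | 2-(benzyloxy)-1,3-dimethoxybenzene | COc1cccc(OC)c1OCc1ccccc1 | intermediate
8 | 3-(benzyloxy)-1-bromo-2,4-dimethoxybenzene | COc1ccc(Br)c(OC)c1OCc1ccccc1 | intermediate
9 | tert-butyl 2-[3-(benzyloxy)-2,4-dimethoxyphenyl]acetate | COc1ccc(CC(=O)OC(C)(C)C)c(OC)c1OCc1ccccc1 | intermediate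
10 | 2-[3-(benzyloxy)-2,4-dimethoxyphenyl]acetic acid | COc1ccc(CC(=O)O)c(OC)c1OCc1ccccc1 | intermediate
11 | (S)-4-benzyl-1,3-oxazolidin-2-one | O=C1OC[C@H](Cc2ccccc2)N1 | starting material
12 | 2-[3-(benzyloxy)-2,4-dimethoxyphenyl]acetic pivalic anhydride | COc1ccc(CC(=O)OC(=O)C(C)(C)C)c(OC)c1OCc1ccccc1 | intermediate (not isolated)
13 | (S)-4-benzyl-3-{2-[3-(benzyloxy)-2,4-dimethoxyphenyl]acetyl}-1,3-oxazolidin-2-one | COc1ccc(CC(=O)N2[C@@H](Cc3ccccc3)COC2=O)c(OC)c1OCc1ccccc1 | intermediate
14 | dibutylboron (Z)-enolate of 13 | CCCCB(CCCC)O/C(=C\c1ccc(OC)c(OCc2ccccc2)c1OC)N1[C@@H](Cc2ccccc2)COC1=O | intermediate (not isolated)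
15 | O-dibutylboryl derivative of aldol 16 | O=C1OC[C@H](Cc2ccccc2)N1C(=O)[C@@H](c1ccc(OC)c(OCc2ccccc2)c1OC)[C@H](OB(CCCC)CCCC)c1c(OC)cc(OCc2ccccc2)cc1CC(=O)OC | intermediate (not isolated)
16 | (S)-4-benzyl-3-[(2S,3S)-2-[3-(benzyloxy)-2,4-dimethoxyphenyl]-3-hydroxy-3-{4-(benzyloxy)-2-methoxy-6-(2-methoxy-2-oxoethyl)phenyl}propanoyl]-1,3-oxazolidin-2-one | O=C1OC[C@H](Cc2ccccc2)N1C(=O)[C@@H](c1ccc(OC)c(OCc2ccccc2)c1OC)[C@H](O)c1c(OC)cc(OCc2ccccc2)cc1CC(=O)OC | intermediate
17 | methyl 2-{5-(benzyloxy)-2-[(1S,2R)-2-[3-(benzyloxy)-2,4-dimethoxyphenyl]-1,3-dihydroxypropyl]-3-methoxyphenyl}acetate | OC[C@@H](c1ccc(OC)c(OCc2ccccc2)c1OC)[C@H](O)c1c(OC)cc(OCc2ccccc2)cc1CC(=O)OC | intermediate (not isolated)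
18 | (S)-6-(benzyloxy)-1-{(R)-1-[3-(benzyloxy)-2,4-dimethoxyphenyl]-2-hydroxyethyl}-8-methoxyisochroman-3-one | OC[C@@H](c1ccc(OC)c(OCc2ccccc2)c1OC)[C@@H]1OC(=O)Cc2cc(OCc3ccccc3)cc(OC)c21 | intermediate
19 | 3-(benzyloxy)phenol | Oc1cccc(OCc2ccccc2)c1 | starting material
20 | (S)-6-(benzyloxy)-1-{(R)-1-[3-(benzyloxy)-2,4-dimethoxyphenyl]-2-[3-(benzyloxy)phenoxy]ethyl}-8-methoxyisochroman-3-one | c1ccccc1COc1cccc(OC[C@@H](c2ccc(OC)c(OCc3ccccc3)c2OC)[C@@H]2OC(=O)Cc3cc(OCc4ccccc4)cc(OC)c32)c1 | intermediate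
21 | 2-{5-(benzyloxy)-2-[(3R,4S)-7-(benzyloxy)-3-[3-(benzyloxy)-2,4-dimethoxyphenyl]chroman-4-yl]-3-methoxyphenyl}acetic acid | COc1ccc([C@@H]2COc3cc(OCc4ccccc4)ccc3[C@H]2c2c(OC)cc(OCc3ccccc3)cc2CC(=O)O)c(OC)c1OCc1ccccc1 | intermediate
22 | 2-{5-(benzyloxy)-2-[(3R,4S)-7-(benzyloxy)-3-[3-(benzyloxy)-2,4-dimethoxyphenyl]chroman-4-yl]-3-methoxyphenyl}-1-(1H-imidazol-1-yl)ethan-1-one | COc1ccc([C@@H]2COc3cc(OCc4ccccc4)ccc3[C@H]2c2c(OC)cc(OCc3ccccc3)cc2CC(=O)n2ccnc2)c(OC)c1OCc1ccccc1 | intermediate
23 | 2,4-dihydroxybenzaldehyde | O=Cc1ccc(O)cc1O | starting material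
24 | 4-(benzyloxy)-2-hydroxybenzaldehyde | O=Cc1ccc(OCc2ccccc2)cc1O | intermediate
25 | 4-(benzyloxy)-2-[(tert-butyldimethylsilyl)oxy]benzaldehyde | O=Cc1ccc(OCc2ccccc2)cc1O[Si](C)(C)C(C)(C)C | intermediate
26 | {4-(benzyloxy)-2-[(tert-butyldimethylsilyl)oxy]phenyl}methanol | OCc1ccc(OCc2ccccc2)cc1O[Si](C)(C)C(C)(C)C | intermediate
27 | [5-(benzyloxy)-2-(bromomethyl)phenoxy](tert-butyl)dimethylsilane | CC(C)(C)[Si](C)(C)Oc1cc(OCc2ccccc2)ccc1CBr | intermediate
28 | 3-(benzyloxy)-6-methylidenecyclohexa-2,4-dien-1-one | C=C1C=CC(OCc2ccccc2)=CC1=O | intermediate (not isolated)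
29 | (R)-7-(benzyloxy)-3-{5-(benzyloxy)-2-[(3R,4S)-7-(benzyloxy)-3-[3-(benzyloxy)-2,4-dimethoxyphenyl]chroman-4-yl]-3-methoxyphenyl}chroman-2-one | COc1ccc([C@@H]2COc3cc(OCc4ccccc4)ccc3[C@H]2c2c(OC)cc(OCc3ccccc3)cc2[C@@H]2C(=O)Oc3cc(OCc4ccccc4)ccc3C2)c(OC)c1OCc1ccccc1 | intermediate
30 | 5-(benzyloxy)-2-[(R)-2-{5-(benzyloxy)-2-[(3R,4S)-7-(benzyloxy)-3-[3-(benzyloxy)-2,4-dimethoxyphenyl]chroman-4-yl]-3-methoxyphenyl}-3-hydroxypropyl]phenol | COc1ccc([C@@H]2COc3cc(OCc4ccccc4)ccc3[C@H]2c2c(OC)cc(OCc3ccccc3)cc2[C@H](CO)Cc2ccc(OCc3ccccc3)cc2O)c(OC)c1OCc1ccccc1 | intermediate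
31 | (3R,4S)-7-(benzyloxy)-4-{4-(benzyloxy)-2-[(R)-7-(benzyloxy)chroman-3-yl]-6-methoxyphenyl}-3-[3-(benzyloxy)-2,4-dimethoxyphenyl]chroman | COc1ccc([C@@H]2COc3cc(OCc4ccccc4)ccc3[C@H]2c2c(OC)cc(OCc3ccccc3)cc2[C@@H]2COc3cc(OCc4ccccc4)ccc3C2)c(OC)c1OCc1ccccc1 | intermediate
32 | (3R,4S)-4-{4-hydroxy-2-[(R)-7-hydroxychroman-3-yl]-6-methoxyphenyl}-3-(3-hydroxy-2,4-dimethoxyphenyl)chroman-7-ol | COc1ccc([C@@H]2COc3cc(O)ccc3[C@H]2c2c(OC)cc(O)cc2[C@@H]2COc3cc(O)ccc3C2)c(OC)c1O | target

Total step count: 21 steps.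
Longest linear sequence: 14 steps (steps 4 to 13, then 18 to 21).

Steps most likely to fail

Step 18. The azolium enolate carries a very large ortho branch on ring D. Carbon–carbon bond formation may therefore be slower than oligomerisation of the methide, the facial selectivity may be poor or mismatched with the existing centres, and C3' may epimerise in the basic medium. The fallback sets out from 21 (with 27) and returns at 30. Acid 21 is acylated onto (R)-4-benzyl-1,3-oxazolidin-2-one (PivCl, Et3N, then the oxazolidinone and LiCl) to give the (R)-oxazolidinone imide F1. Its sodium enolate (NaN(SiMe3)2, THF, −78 °C) is benzylated by 27 on the face away from the auxiliary benzyl group, an Evans alkylation of the kind used for isoflavans, to give the C3' benzylated imide F2 with C3' R. LiBH4 removes the auxiliary and gives the silyl ether alcohol F3, and Bu4NF frees the ring F phenol to give 30.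

Step 9. Addition to the doubly ortho-substituted, donor-deactivated aldehyde may be slow, and the aldol may revert during work-up. The fallback sets out from 5 and 10 and returns at 21; it replaces carbonyl addition by an irreversible SN1-type alkylation in which the electron-rich ring D is an asset.
- Aldehyde 5 is converted (HC(OMe)3, TsOH cat., MeOH) into the dimethyl acetal F4.
- Acid 10 is coupled (EDC·HCl, DMAP) with (R)-4-isopropyl-1,3-thiazolidine-2-thione to the thioimide F5. The (R) auxiliary is needed because the chelated titanium enolate is attacked on the face opposite to that used by the boron enolate.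
- The chlorotitanium enolate of F5 (TiCl4, i-Pr2NEt, CH2Cl2, −78 °C) is alkylated by the oxocarbenium ion released from F4 with BF3·OEt2, giving the anti β-methoxy adduct F6 with the α-carbon S.
- NaBH4 removes the auxiliary without touching the ester and gives the methoxy alcohol F7.
- Mitsunobu etherification with 19 gives the aryl ether F8.
- BF3·OEt2 ionises the benzylic methyl ether and ring A closes as in step 12 to the chroman methyl ester F9.
- LiOH saponification gives 21.

Step 10. In the basic borohydride medium the aldol may cleave by retro-aldol reaction, or may eliminate once the carbinol has closed onto the ester ahead of imide reduction; lactonisation of the hindered carbinol may also stay incomplete. The fallback sets out from 16 and returns at 18. LiOH/H2O2 (THF/H2O, 0 °C) cleaves the imide hydrolytically to the hydroxy acid F10. BH3·SMe2 (THF, 0 °C) then reduces the carboxylic acid in the presence of the methyl ester in a non-basic medium to give 17, and DBU in toluene closes the lactone 18.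

Further compounds
F1 | step 18 | (R)-4-benzyl-3-(2-{5-(benzyloxy)-2-[(3R,4S)-7-(benzyloxy)-3-[3-(benzyloxy)-2,4-dimethoxyphenyl]chroman-4-yl]-3-methoxyphenyl}acetyl)-1,3-oxazolidin-2-one | COc1ccc([C@@H]2COc3cc(OCc4ccccc4)ccc3[C@H]2c2c(OC)cc(OCc3ccccc3)cc2CC(=O)N2[C@H](Cc3ccccc3)COC2=O)c(OC)c1OCc1ccccc1
F2 | step 18 | (R)-4-benzyl-3-[(R)-2-{5-(benzyloxy)-2-[(3R,4S)-7-(benzyloxy)-3-[3-(benzyloxy)-2,4-dimethoxyphenyl]chroman-4-yl]-3-methoxyphenyl}-3-{4-(benzyloxy)-2-[(tert-butyldimethylsilyl)oxy]phenyl}propanoyl]-1,3-oxazolidin-2-one | COc1ccc([C@@H]2COc3cc(OCc4ccccc4)ccc3[C@H]2c2c(OC)cc(OCc3ccccc3)cc2[C@@H](Cc2ccc(OCc3ccccc3)cc2O[Si](C)(C)C(C)(C)C)C(=O)N2[C@H](Cc3ccccc3)COC2=O)c(OC)c1OCc1ccccc1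
F3 | step 18 | (R)-2-{5-(benzyloxy)-2-[(3R,4S)-7-(benzyloxy)-3-[3-(benzyloxy)-2,4-dimethoxyphenyl]chroman-4-yl]-3-methoxyphenyl}-3-{4-(benzyloxy)-2-[(tert-butyldimethylsilyl)oxy]phenyl}propan-1-ol | COc1ccc([C@@H]2COc3cc(OCc4ccccc4)ccc3[C@H]2c2c(OC)cc(OCc3ccccc3)cc2[C@@H](Cc2ccc(OCc3ccccc3)cc2O[Si](C)(C)C(C)(C)C)CO)c(OC)c1OCc1ccccc1
F4 | step 9 | methyl 2-[5-(benzyloxy)-2-(dimethoxymethyl)-3-methoxyphenyl]acetate | COC(=O)Cc1cc(OCc2ccccc2)cc(OC)c1C(OC)OC
F5 | step 9 | 2-[3-(benzyloxy)-2,4-dimethoxyphenyl]-1-[(R)-4-isopropyl-2-thioxo-1,3-thiazolidin-3-yl]ethan-1-one | COc1ccc(CC(=O)N2[C@H](C(C)C)CSC2=S)c(OC)c1OCc1ccccc1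
F6 | step 9 | methyl 2-{5-(benzyloxy)-2-[(1R,2S)-2-[3-(benzyloxy)-2,4-dimethoxyphenyl]-3-[(R)-4-isopropyl-2-thioxo-1,3-thiazolidin-3-yl]-1-methoxy-3-oxopropyl]-3-methoxyphenyl}acetate | S=C1SC[C@@H](C(C)C)N1C(=O)[C@@H](c1ccc(OC)c(OCc2ccccc2)c1OC)[C@@H](OC)c1c(OC)cc(OCc2ccccc2)cc1CC(=O)OC
F7 | step 9 | methyl 2-{5-(benzyloxy)-2-[(1R,2R)-2-[3-(benzyloxy)-2,4-dimethoxyphenyl]-3-hydroxy-1-methoxypropyl]-3-methoxyphenyl}acetate | OC[C@@H](c1ccc(OC)c(OCc2ccccc2)c1OC)[C@@H](OC)c1c(OC)cc(OCc2ccccc2)cc1CC(=O)OC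
F8 | step 9 | methyl 2-{5-(benzyloxy)-2-[(1R,2R)-2-[3-(benzyloxy)-2,4-dimethoxyphenyl]-3-[3-(benzyloxy)phenoxy]-1-methoxypropyl]-3-methoxyphenyl}acetate | c1ccccc1COc1cccc(OC[C@@H](c2ccc(OC)c(OCc3ccccc3)c2OC)[C@@H](OC)c2c(OC)cc(OCc3ccccc3)cc2CC(=O)OC)c1
F9 | step 9 | methyl 2-{5-(benzyloxy)-2-[(3R,4S)-7-(benzyloxy)-3-[3-(benzyloxy)-2,4-dimethoxyphenyl]chroman-4-yl]-3-methoxyphenyl}acetate | COc1ccc([C@@H]2COc3cc(OCc4ccccc4)ccc3[C@H]2c2c(OC)cc(OCc3ccccc3)cc2CC(=O)OC)c(OC)c1OCc1ccccc1
F10 | step 10 | (2S,3S)-2-[3-(benzyloxy)-2,4-dimethoxyphenyl]-3-hydroxy-3-{4-(benzyloxy)-2-methoxy-6-(2-methoxy-2-oxoethyl)phenyl}propanoic acid | OC(=O)[C@@H](c1ccc(OC)c(OCc2ccccc2)c1OC)[C@H](O)c1c(OC)cc(OCc2ccccc2)cc1CC(=O)OC
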